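**Strategy**

The synthesis rests on cutting ring A of the flavanone at two neighbouring bonds, C7–O and C8–C1''. C7 and C8 are adjacent, C8 is flanked by the pyranone oxygen (O1 on C8a), and C6 carries only hydrogen. A 7,8-aryne of the chromone can therefore take up a carboxylate oxygen at C7 and pass the acyl group on to C8. The phenol and the whole C1''–C9'' chain arrive in one operation, and no contest between C6 and C8 has to be won. The aryne precursor is 5-methoxy-8-trimethylsilylchromon-7-yl triflate; its partner is the MOM-protected (3R,4E,7S)-3,9-diaryl-7-oxygenated non-4-enoic acid. Ketone reduction, aryl conjugate addition and MOM removal complete the target.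

Key step: step 15

Remark: the antipodes of the chiral reagents in steps 10 and 18 are chosen by analogy with the accepted facial models (methyl-ketone diisopinocampheyl enolborinates reacting in the opposite sense to the corresponding allylboranes; pyridine-oxazoline palladium additions to cyclic enones); if either model does not transfer, the mirror-image reagent is used.

**Route**

Step 1
Reactants: 1 5-methoxyresorcinol
Product: 2 1-methoxy-3,5-bis(methoxymethoxy)benzene
Conditions: MOMCl, i-Pr2NEt, CH2Cl2, 0 °C to rt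
Reagents that add atoms: chloromethyl methyl ether, COCCl
Why: Double O-alkylation of the phenols with the α-chloro ether (Williamson-type acetal formation) should proceed cleanly under amine base and installs the two strongest ortho-directing groups on the future O1 and O7.

Step 2
Reactants: 2 1-methoxy-3,5-bis(methoxymethoxy)benzene
Product: 4 [4-methoxy-2,6-bis(methoxymethoxy)phenyl]trimethylsilane, via aryllithium 3 (not isolated)
Conditions: n-BuLi, THF, 0 °C; then Me3SiCl, 0 °C to rt; neutral work-up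
Reagents that add atoms: chlorotrimethylsilane, C[Si](C)(C)Cl
Why: Directed ortho-metalation should occur at the carbon flanked by both methoxymethoxy groups, the most acidic and doubly chelated site, so the silyl quench places silicon on the future C8.

Step 3
Reactants: 4 [4-methoxy-2,6-bis(methoxymethoxy)phenyl]trimethylsilane; 5 3-(trimethylsilyl)prop-2-ynal
Product: 7 rac-1-[6-methoxy-2,4-bis(methoxymethoxy)-3-(trimethylsilyl)phenyl]-3-(trimethylsilyl)prop-2-yn-1-ol, via aryllithium 6 (not isolated)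
Conditions: n-BuLi, N,N,N',N'-tetramethylethylenediamine, THF, 0 °C; then 5, −78 °C
Reagents that add atoms: none
Why: A second directed ortho-metalation can only take place at the two equivalent C–H positions between OMe and OMOM, and 1,2-addition of the aryllithium to the non-enolisable ynal then fixes the future C4 on C4a without a regiochemical question; the new carbinol centre is racemic and is erased in step 4.

Step 4
Reactants: 7 rac-1-[6-methoxy-2,4-bis(methoxymethoxy)-3-(trimethylsilyl)phenyl]-3-(trimethylsilyl)prop-2-yn-1-ol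
Product: 8 1-[6-methoxy-2,4-bis(methoxymethoxy)-3-(trimethylsilyl)phenyl]-3-(trimethylsilyl)prop-2-yn-1-one
Conditions: MnO2 (activated, excess), CH2Cl2, rt
Reagents that add atoms: none
Why: Oxidation of a benzylic and propargylic alcohol by activated MnO2 is fast and neutral, which spares the acid-labile trioxygenated aryl–silicon bond.

Step 5
Reactants: 8 1-[6-methoxy-2,4-bis(methoxymethoxy)-3-(trimethylsilyl)phenyl]-3-(trimethylsilyl)prop-2-yn-1-one
Product: 11 7-hydroxy-5-methoxy-8-(trimethylsilyl)-4H-chromen-4-one, via bis(silyl ether) 9 (not isolated), via dihydroxy ynone 10 (not isolated)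
Conditions: Me3SiOTf, 2,2'-bipyridyl, MeCN, 0 °C to rt; then K2CO3, MeOH, rt
Reagents that add atoms: none
Why: Aprotic MOM cleavage with the silyl triflate–bipyridyl pair converts the aryl acetals into silyl ethers without the protic acid that would protodesilylate this very electron-rich aryl silane (ipso attack by a silyl electrophile is degenerate), and carbonate in methanol then removes the O- and alkynyl-silyl groups so that the ortho-phenoxide closes the pyranone by 6-endo-dig oxa-Michael addition.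

Step 6
Reactants: 11 7-hydroxy-5-methoxy-8-(trimethylsilyl)-4H-chromen-4-one
Product: 12 5-methoxy-4-oxo-8-(trimethylsilyl)-4H-chromen-7-yl trifluoromethanesulfonate
Conditions: PhNTf2, K2CO3, DMF, rt
Reagents that add atoms: N-phenylbis(trifluoromethanesulfonimide), O=S(=O)(N(c1ccccc1)S(=O)(=O)C(F)(F)F)C(F)(F)F
Why: O-Sulfonylation of the acidic 7-phenoxide with the mild triflimide reagent should give the ortho-silyl aryl triflate without the carbonyl activation that triflic anhydride can cause on a 4-pyranone.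

Step 7
Reactants: 13 (E)-4-(4-hydroxyphenyl)but-3-en-2-one
Product: 14 (E)-4-[4-(methoxymethoxy)phenyl]but-3-en-2-one
Conditions: MOMCl, i-Pr2NEt, CH2Cl2, 0 °C to rt
Reagents that add atoms: chloromethyl methyl ether, COCCl
Why: Phenol O-alkylation with the α-chloro ether under amine base masks the acidic OH before the enolisation chemistry and leaves the enone untouched.

Step 8
Reactants: 15 methyl 3-(4-hydroxyphenyl)propanoate
Product: 16 methyl 3-[4-(methoxymethoxy)phenyl]propanoate
Conditions: MOMCl, i-Pr2NEt, CH2Cl2, 0 °C to rt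
Reagents that add atoms: chloromethyl methyl ether, COCCl
Why: The same phenol O-alkylation gives an acetal that survives hydride, enolate and fluoride conditions later in the route.

Step 9
Reactants: 16 methyl 3-[4-(methoxymethoxy)phenyl]propanoate
Product: 17 3-[4-(methoxymethoxy)phenyl]propanal
Conditions: i-Bu2AlH, CH2Cl2, −78 °C
Reagents that add atoms: none
Why: Partial ester reduction at −78 °C stops at the tetrahedral aluminium hemiacetal, which releases the aldehyde only on work-up.

Step 10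
Reactants: 14 (E)-4-[4-(methoxymethoxy)phenyl]but-3-en-2-one; 17 3-[4-(methoxymethoxy)phenyl]propanal
Product: 19 (1E,5S)-5-hydroxy-1,7-bis[4-(methoxymethoxy)phenyl]hept-1-en-3-one, via enol borinate 18 (not isolated)
Conditions: (−)-B-chlorodiisopinocampheylborane ((−)-Ipc2BCl), Et3N, Et2O, 0 °C; then 17, −78 to −20 °C; then H2O2, MeOH, pH 7 buffer
Reagents that add atoms: none
Why: Boron-mediated aldol addition in which the chloroborane enolises the methyl ketone on its only enolisable side and the diisopinocampheyl ligands direct attack of the enol borinate on the re face of the aldehyde in a cyclic transition state, setting C5 as (S); any minor (5R) enantiomer becomes a separable diastereomer after step 12.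

Step 11
Reactants: 19 (1E,5S)-5-hydroxy-1,7-bis[4-(methoxymethoxy)phenyl]hept-1-en-3-one
Product: 20 (1E,5S)-5-(methoxymethoxy)-1,7-bis[4-(methoxymethoxy)phenyl]hept-1-en-3-one
Conditions: MOMCl, i-Pr2NEt, CH2Cl2, 0 °C to rt
Reagents that add atoms: chloromethyl methyl ether, COCCl
Why: Acetal formation at the secondary hydroxyl under a non-nucleophilic amine base protects the future C7'' oxygen without the retro-aldol or β-elimination that stronger bases would risk.

Step 12
Reactants: 20 (1E,5S)-5-(methoxymethoxy)-1,7-bis[4-(methoxymethoxy)phenyl]hept-1-en-3-one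
Product: 21 (1E,3R,5S)-5-(methoxymethoxy)-1,7-bis[4-(methoxymethoxy)phenyl]hept-1-en-3-ol
Conditions: (S)-1-methyl-3,3-diphenyltetrahydro-1H,3H-pyrrolo[1,2-c][1,3,2]oxazaborole ((S)-Me-CBS, 20 mol %), catecholborane, toluene, −78 °C
Reagents that add atoms: none
Why: CBS reduction in which the styryl group acts as the large substituent should deliver hydride to the face dictated by the (S)-oxazaborolidine and set C3 as (R), anti to C5, while catecholborane gives clean 1,2-reduction of the enone.

Step 13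
Reactants: 21 (1E,3R,5S)-5-(methoxymethoxy)-1,7-bis[4-(methoxymethoxy)phenyl]hept-1-en-3-ol
Product: 22 (1E,3R,5S)-5-(methoxymethoxy)-1,7-bis[4-(methoxymethoxy)phenyl]hept-1-en-3-yl acetate
Conditions: Ac2O, pyridine, 4-(dimethylamino)pyridine (cat.), CH2Cl2, 0 °C
Reagents that add atoms: acetic anhydride, CC(=O)OC(C)=O
Why: Standard acylation of the allylic alcohol under basic conditions retains the C3 configuration and provides the ester needed for the sigmatropic step.

Step 14
Reactants: 22 (1E,3R,5S)-5-(methoxymethoxy)-1,7-bis[4-(methoxymethoxy)phenyl]hept-1-en-3-yl acetate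
Product: 25 (3R,4E,7S)-7-(methoxymethoxy)-3,9-bis[4-(methoxymethoxy)phenyl]non-4-enoic acid, via silyl ketene acetal 23 (not isolated), via silyl ester 24 (not isolated)
Conditions: LiN(i-Pr)2, Me3SiCl, THF, −78 to 50 °C; then H2O
Reagents that add atoms: none
Why: Ireland–Claisen rearrangement in which the silyl ketene acetal of the acetate reacts through a chair transition state with the C4 chain pseudo-equatorial, so the (3R) carbinol configuration is transferred suprafacially to the new benzylic centre (3R) and the new alkene is E.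

Step 15
Reactants: 12 5-methoxy-4-oxo-8-(trimethylsilyl)-4H-chromen-7-yl trifluoromethanesulfonate; 25 (3R,4E,7S)-7-(methoxymethoxy)-3,9-bis[4-(methoxymethoxy)phenyl]non-4-enoic acid
Product: 27 7-hydroxy-5-methoxy-8-[(3R,4E,7S)-7-(methoxymethoxy)-3,9-bis[4-(methoxymethoxy)phenyl]non-4-enoyl]-4H-chromen-4-one, via chromone aryne 26 (not isolated)
Conditions: 12 (1.5 equiv), CsF (4 equiv), THF, 125 °C, sealed tube
Reagents that add atoms: none
Why: Fluoride attacks silicon and triflate departs to give the 7,8-didehydrochromone 26, whose strained bond is polarised by the inductively withdrawing O1 on C8a so that the cesium carboxylate oxygen adds at C7 and the negative charge develops on C8 next to that oxygen, while C6 with only hydrogen offers no opposing bias and less hindrance. The C8 aryl anion then attacks the neighbouring ester carbonyl through a four-membered alkoxide that opens to the 8-acyl 7-phenoxide, which is protonated on work-up. The closest known reaction type is the fluoride-induced formal insertion of arynes into the C–O bond of carboxylic acids to give ortho-hydroxyaryl ketones, run in hot THF where acyl transfer outruns proton capture. No ring is closed and no stereocentre is formed, and C3'' and C7'' are not α to the new carbonyl and should be unaffected. The selectivities required are O-attack at C7 rather than C8, secured by O1, and reaction of the carboxylate rather than other nucleophiles, secured by MOM protection of every hydroxyl in both partners.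

Step 16
Reactants: 27 7-hydroxy-5-methoxy-8-[(3R,4E,7S)-7-(methoxymethoxy)-3,9-bis[4-(methoxymethoxy)phenyl]non-4-enoyl]-4H-chromen-4-one
Product: 28 5-methoxy-7-(methoxymethoxy)-8-[(3R,4E,7S)-7-(methoxymethoxy)-3,9-bis[4-(methoxymethoxy)phenyl]non-4-enoyl]-4H-chromen-4-one
Conditions: MOMCl, i-Pr2NEt, CH2Cl2, 0 °C to rt
Reagents that add atoms: chloromethyl methyl ether, COCCl
Why: O-Alkylation of the acidic, hydrogen-bonded 7-phenol removes the O–H that would otherwise consume the borane and deliver hydride unselectively in step 17.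

Step 17
Reactants: 28 5-methoxy-7-(methoxymethoxy)-8-[(3R,4E,7S)-7-(methoxymethoxy)-3,9-bis[4-(methoxymethoxy)phenyl]non-4-enoyl]-4H-chromen-4-one
Product: 29 8-[(1S,3R,4E,7S)-1-hydroxy-7-(methoxymethoxy)-3,9-bis[4-(methoxymethoxy)phenyl]non-4-en-1-yl]-5-methoxy-7-(methoxymethoxy)-4H-chromen-4-one
Conditions: (R)-1-methyl-3,3-diphenyltetrahydro-1H,3H-pyrrolo[1,2-c][1,3,2]oxazaborole ((R)-Me-CBS, 20 mol %), catecholborane, toluene/CH2Cl2, −78 to −40 °C
Reagents that add atoms: none
Why: CBS reduction with the aryl ring as the large substituent and the (R)-oxazaborolidine should deliver hydride to the face giving the (1''S) alcohol, catecholborane being chosen because it neither hydroborates the C4''=C5'' alkene nor reduces the s-trans-locked pyranone enone.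

Step 18
Reactants: 29 8-[(1S,3R,4E,7S)-1-hydroxy-7-(methoxymethoxy)-3,9-bis[4-(methoxymethoxy)phenyl]non-4-en-1-yl]-5-methoxy-7-(methoxymethoxy)-4H-chromen-4-one; 30 4-(methoxymethoxy)phenylboronic acid
Product: 31 (2S)-8-[(1S,3R,4E,7S)-1-hydroxy-7-(methoxymethoxy)-3,9-bis[4-(methoxymethoxy)phenyl]non-4-en-1-yl]-5-methoxy-7-(methoxymethoxy)-2-[4-(methoxymethoxy)phenyl]-2,3-dihydro-4H-chromen-4-one
Conditions: Pd(OCOCF3)2 (10 mol %), (R)-4-tert-butyl-2-(pyridin-2-yl)-4,5-dihydrooxazole (12 mol %), NH4PF6 (30 mol %), H2O (5 equiv), ClCH2CH2Cl, 40–60 °C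
Reagents that add atoms: none
Why: Palladium-catalysed asymmetric conjugate addition of the arylboronic acid (transmetalation to a cationic divalent palladium–aryl species, enantiodetermining carbopalladation of C2=C3, protonolysis of the palladium enolate) should give the flavanone with C2 set as (S) by the (R)-pyridine-oxazoline ligand in a water-tolerant, nearly neutral medium.

Step 19
Reactants: 31 (2S)-8-[(1S,3R,4E,7S)-1-hydroxy-7-(methoxymethoxy)-3,9-bis[4-(methoxymethoxy)phenyl]non-4-en-1-yl]-5-methoxy-7-(methoxymethoxy)-2-[4-(methoxymethoxy)phenyl]-2,3-dihydro-4H-chromen-4-one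
Product: 33 (2S)-8-[(1S,3R,4E,7S)-1,7-dihydroxy-3,9-bis(4-hydroxyphenyl)non-4-en-1-yl]-7-hydroxy-2-(4-hydroxyphenyl)-5-methoxy-2,3-dihydro-4H-chromen-4-one, via silylated pyridinium salt 32 (not isolated)
Conditions: Me3SiOTf, 2,2'-bipyridyl, MeCN, 0 °C to rt; then H2O, rt
Reagents that add atoms: none
Why: Aprotic MOM cleavage by the silyl triflate–bipyridyl pair turns the aryl acetals into silyl ethers and the alkyl acetal into a pyridinium acetal, all hydrolysed by water, so the ionisable ortho-oxygenated benzylic alcohol at C1'' and the base-sensitive C2 of the flavanone never meet strong protic acid or base.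

**Compound list**

1 | 5-methoxyresorcinol | COc1cc(O)cc(O)c1 | starting material
2 | 1-methoxy-3,5-bis(methoxymethoxy)benzene | COCOc1cc(OC)cc(OCOC)c1 | intermediate
3 | [4-methoxy-2,6-bis(methoxymethoxy)phenyl]lithium | [Li]c1c(OCOC)cc(OC)cc1OCOC | intermediate
4 | [4-methoxy-2,6-bis(methoxymethoxy)phenyl]trimethylsilane | COCOc1cc(OC)cc(OCOC)c1[Si](C)(C)C | intermediate
5 | 3-(trimethylsilyl)prop-2-ynal | C[Si](C)(C)C#CC=O | starting material
6 | [6-methoxy-2,4-bis(methoxymethoxy)-3-(trimethylsilyl)phenyl]lithium | [Li]c1c(OC)cc(OCOC)c([Si](C)(C)C)c1OCOC | intermediate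
7 | rac-1-[6-methoxy-2,4-bis(methoxymethoxy)-3-(trimethylsilyl)phenyl]-3-(trimethylsilyl)prop-2-yn-1-ol | COc1cc(OCOC)c([Si](C)(C)C)c(OCOC)c1C(O)C#C[Si](C)(C)C | intermediate
8 | 1-[6-methoxy-2,4-bis(methoxymethoxy)-3-(trimethylsilyl)phenyl]-3-(trimethylsilyl)prop-2-yn-1-one | COc1cc(OCOC)c([Si](C)(C)C)c(OCOC)c1C(=O)C#C[Si](C)(C)C | intermediate
9 | 1-[6-methoxy-3-(trimethylsilyl)-2,4-bis(trimethylsilyloxy)phenyl]-3-(trimethylsilyl)prop-2-yn-1-one | COc1cc(O[Si](C)(C)C)c([Si](C)(C)C)c(O[Si](C)(C)C)c1C(=O)C#C[Si](C)(C)C | intermediate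
10 | 1-[2,4-dihydroxy-6-methoxy-3-(trimethylsilyl)phenyl]prop-2-yn-1-one | COc1cc(O)c([Si](C)(C)C)c(O)c1C(=O)C#C | intermediate
11 | 7-hydroxy-5-methoxy-8-(trimethylsilyl)-4H-chromen-4-one | COc1cc(O)c([Si](C)(C)C)c2c1C(=O)C=CO2 | intermediate
12 | 5-methoxy-4-oxo-8-(trimethylsilyl)-4H-chromen-7-yl trifluoromethanesulfonate | COc1cc(OS(=O)(=O)C(F)(F)F)c([Si](C)(C)C)c2c1C(=O)C=CO2 | intermediate
13 | (E)-4-(4-hydroxyphenyl)but-3-en-2-one | CC(=O)/C=C/c1ccc(O)cc1 | starting material
14 | (E)-4-[4-(methoxymethoxy)phenyl]but-3-en-2-one | CC(=O)/C=C/c1ccc(OCOC)cc1 | intermediate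
15 | methyl 3-(4-hydroxyphenyl)propanoate | COC(=O)CCc1ccc(O)cc1 | starting material
16 | methyl 3-[4-(methoxymethoxy)phenyl]propanoate | COCOc1ccc(CCC(=O)OC)cc1 | intermediate
17 | 3-[4-(methoxymethoxy)phenyl]propanal | COCOc1ccc(CCC=O)cc1 | intermediate
18 | (3E)-4-[4-(methoxymethoxy)phenyl]buta-1,3-dien-2-yl diisopinocampheylborinate (from (−)-Ipc2BCl) | C=C(/C=C/c1ccc(OCOC)cc1)OB([C@@H]1C[C@@H]2C[C@H]([C@H]1C)C2(C)C)[C@@H]1C[C@@H]2C[C@H]([C@H]1C)C2(C)C | intermediate
19 | (1E,5S)-5-hydroxy-1,7-bis[4-(methoxymethoxy)phenyl]hept-1-en-3-one | COCOc1ccc(/C=C/C(=O)C[C@@H](O)CCc2ccc(OCOC)cc2)cc1 | intermediate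
20 | (1E,5S)-5-(methoxymethoxy)-1,7-bis[4-(methoxymethoxy)phenyl]hept-1-en-3-one | COCOc1ccc(/C=C/C(=O)C[C@@H](OCOC)CCc2ccc(OCOC)cc2)cc1 | intermediate
21 | (1E,3R,5S)-5-(methoxymethoxy)-1,7-bis[4-(methoxymethoxy)phenyl]hept-1-en-3-ol | COCOc1ccc(/C=C/[C@H](O)C[C@@H](OCOC)CCc2ccc(OCOC)cc2)cc1 | intermediate
22 | (1E,3R,5S)-5-(methoxymethoxy)-1,7-bis[4-(methoxymethoxy)phenyl]hept-1-en-3-yl acetate | COCOc1ccc(/C=C/[C@H](OC(C)=O)C[C@@H](OCOC)CCc2ccc(OCOC)cc2)cc1 | intermediate
23 | trimethyl[(1-{[(1E,3R,5S)-5-(methoxymethoxy)-1,7-bis[4-(methoxymethoxy)phenyl]hept-1-en-3-yl]oxy}ethenyl)oxy]silane | COCOc1ccc(/C=C/[C@H](OC(=C)O[Si](C)(C)C)C[C@@H](OCOC)CCc2ccc(OCOC)cc2)cc1 | intermediate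
24 | trimethylsilyl (3R,4E,7S)-7-(methoxymethoxy)-3,9-bis[4-(methoxymethoxy)phenyl]non-4-enoate | C[Si](C)(C)OC(=O)C[C@H](/C=C/C[C@@H](OCOC)CCc1ccc(OCOC)cc1)c1ccc(OCOC)cc1 | intermediate
25 | (3R,4E,7S)-7-(methoxymethoxy)-3,9-bis[4-(methoxymethoxy)phenyl]non-4-enoic acid | OC(=O)C[C@H](/C=C/C[C@@H](OCOC)CCc1ccc(OCOC)cc1)c1ccc(OCOC)cc1 | intermediate
26 | 5-methoxy-7,8-didehydro-4H-chromen-4-one | COC1=CC#CC2=C1C(=O)C=CO2 | intermediate
27 | 7-hydroxy-5-methoxy-8-[(3R,4E,7S)-7-(methoxymethoxy)-3,9-bis[4-(methoxymethoxy)phenyl]non-4-enoyl]-4H-chromen-4-one | COc1cc(O)c(C(=O)C[C@H](/C=C/C[C@@H](OCOC)CCc2ccc(OCOC)cc2)c2ccc(OCOC)cc2)c2c1C(=O)C=CO2 | intermediate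
28 | 5-methoxy-7-(methoxymethoxy)-8-[(3R,4E,7S)-7-(methoxymethoxy)-3,9-bis[4-(methoxymethoxy)phenyl]non-4-enoyl]-4H-chromen-4-one | COc1cc(OCOC)c(C(=O)C[C@H](/C=C/C[C@@H](OCOC)CCc2ccc(OCOC)cc2)c2ccc(OCOC)cc2)c2c1C(=O)C=CO2 | intermediate
29 | 8-[(1S,3R,4E,7S)-1-hydroxy-7-(methoxymethoxy)-3,9-bis[4-(methoxymethoxy)phenyl]non-4-en-1-yl]-5-methoxy-7-(methoxymethoxy)-4H-chromen-4-one | COc1cc(OCOC)c([C@@H](O)C[C@H](/C=C/C[C@@H](OCOC)CCc2ccc(OCOC)cc2)c2ccc(OCOC)cc2)c2c1C(=O)C=CO2 | intermediate
30 | 4-(methoxymethoxy)phenylboronic acid | COCOc1ccc(B(O)O)cc1 | starting material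
31 | (2S)-8-[(1S,3R,4E,7S)-1-hydroxy-7-(methoxymethoxy)-3,9-bis[4-(methoxymethoxy)phenyl]non-4-en-1-yl]-5-methoxy-7-(methoxymethoxy)-2-[4-(methoxymethoxy)phenyl]-2,3-dihydro-4H-chromen-4-one | COc1cc(OCOC)c([C@@H](O)C[C@H](/C=C/C[C@@H](OCOC)CCc2ccc(OCOC)cc2)c2ccc(OCOC)cc2)c2c1C(=O)C[C@@H](c1ccc(OCOC)cc1)O2 | intermediate
32 | pentakis(trimethylsilyl) ether of the target carrying a 1-(alkoxymethyl)-2,2'-bipyridin-1-ium group on O7'', triflate salt | COc1cc(O[Si](C)(C)C)c([C@@H](O[Si](C)(C)C)C[C@H](/C=C/C[C@@H](OC[n+]2ccccc2-c2ccccn2)CCc2ccc(O[Si](C)(C)C)cc2)c2ccc(O[Si](C)(C)C)cc2)c2c1C(=O)C[C@@H](c1ccc(O[Si](C)(C)C)cc1)O2.[O-]S(=O)(=O)C(F)(F)F | intermediate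
33 | (2S)-8-[(1S,3R,4E,7S)-1,7-dihydroxy-3,9-bis(4-hydroxyphenyl)non-4-en-1-yl]-7-hydroxy-2-(4-hydroxyphenyl)-5-methoxy-2,3-dihydro-4H-chromen-4-one | COc1cc(O)c([C@@H](O)C[C@H](/C=C/C[C@@H](O)CCc2ccc(O)cc2)c2ccc(O)cc2)c2c1C(=O)C[C@@H](c1ccc(O)cc1)O2 | target

**Step count and risks**

Total step count: 19. Longest linear sequence: 12 steps (steps 8–19, from 15).

Steps most likely to fail:

1. Step 15 (aryne insertion). The C8 aryl anion may be protonated before it reaches the ester carbonyl, leaving only an O-aryl ester. The aryne may also be consumed by an ene reaction with the chain alkene, by the pyranone carbonyl, or by arylation of the product phenoxide. The fallback sets out from 11 and 25 and comes back at 28. Ipso-iododesilylation of 11 with ICl should give 7-hydroxy-8-iodo-5-methoxy-4H-chromen-4-one F1, whose phenol is protected with MOMCl and i-Pr2NEt as 8-iodo-5-methoxy-7-(methoxymethoxy)-4H-chromen-4-one F2. Acid 25 is reduced with LiAlH4 to (3R,4E,7S)-7-(methoxymethoxy)-3,9-bis[4-(methoxymethoxy)phenyl]non-4-en-1-ol F3 and oxidised with Dess–Martin periodinane to (3R,4E,7S)-7-(methoxymethoxy)-3,9-bis[4-(methoxymethoxy)phenyl]non-4-enal F4. Iodine–magnesium exchange of F2 with i-PrMgCl·LiCl at −40 °C gives [5-methoxy-7-(methoxymethoxy)-4-oxo-4H-chromen-8-yl]magnesium chloride F5, which adds to F4 to give 8-[(3R,4E,7S)-1-hydroxy-7-(methoxymethoxy)-3,9-bis[4-(methoxymethoxy)phenyl]non-4-en-1-yl]-5-methoxy-7-(methoxymethoxy)-4H-chromen-4-one F6 as a mixture of C1'' epimers. Dess–Martin oxidation of F6 then gives ketone 28. Here the silicon of 11 serves only as a regiochemical marker for C8.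

2. Step 18 (conjugate addition). Carbopalladation of this electron-rich, 8-substituted chromone may be slow, facial selectivity may be eroded by the neighbouring C1'' centre, and the benzylic alcohol may ionise on prolonged heating. The fallback sets out from 29 and comes back at 31. Addition of 30 with Pd(OCOCF3)2 and achiral 2,2'-bipyridyl should give 31 together with its C2 epimer, (2R)-8-[(1S,3R,4E,7S)-1-hydroxy-7-(methoxymethoxy)-3,9-bis[4-(methoxymethoxy)phenyl]non-4-en-1-yl]-5-methoxy-7-(methoxymethoxy)-2-[4-(methoxymethoxy)phenyl]-2,3-dihydro-4H-chromen-4-one F7. The two are diastereomers and are separated by preparative chromatography. F7 is re-equilibrated at C2 with catalytic piperidine in ethanol through the ring-opened (E)-1-{2-hydroxy-3-[(1S,3R,4E,7S)-1-hydroxy-7-(methoxymethoxy)-3,9-bis[4-(methoxymethoxy)phenyl]non-4-en-1-yl]-6-methoxy-4-(methoxymethoxy)phenyl}-3-[4-(methoxymethoxy)phenyl]prop-2-en-1-one F8 and returned to the separation.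

3. Step 17 (ketone reduction). The twisted, doubly ortho-substituted ketone may react slowly and with poor facial discrimination, and the catalyst may be held by the pyranone carbonyl. The fallback sets out from 28 and comes back at 29. Unselective reduction with NaBH4 in THF/MeOH at −40 °C should give 29 together with its C1'' epimer, 8-[(1R,3R,4E,7S)-1-hydroxy-7-(methoxymethoxy)-3,9-bis[4-(methoxymethoxy)phenyl]non-4-en-1-yl]-5-methoxy-7-(methoxymethoxy)-4H-chromen-4-one F9. After chromatographic separation of the diastereomers, F9 is oxidised back to 28 with Dess–Martin periodinane and recycled.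

**Further compounds**

F1 | step 15 | 7-hydroxy-8-iodo-5-methoxy-4H-chromen-4-one | COc1cc(O)c(I)c2c1C(=O)C=CO2
F2 | step 15 | 8-iodo-5-methoxy-7-(methoxymethoxy)-4H-chromen-4-one | COc1cc(OCOC)c(I)c2c1C(=O)C=CO2
F3 | step 15 | (3R,4E,7S)-7-(methoxymethoxy)-3,9-bis[4-(methoxymethoxy)phenyl]non-4-en-1-ol | OCC[C@H](/C=C/C[C@@H](OCOC)CCc1ccc(OCOC)cc1)c1ccc(OCOC)cc1
F4 | step 15 | (3R,4E,7S)-7-(methoxymethoxy)-3,9-bis[4-(methoxymethoxy)phenyl]non-4-enal | O=CC[C@H](/C=C/C[C@@H](OCOC)CCc1ccc(OCOC)cc1)c1ccc(OCOC)cc1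
F5 | step 15 | [5-methoxy-7-(methoxymethoxy)-4-oxo-4H-chromen-8-yl]magnesium chloride | COc1cc(OCOC)c([Mg]Cl)c2c1C(=O)C=CO2
F6 | step 15 | 8-[(3R,4E,7S)-1-hydroxy-7-(methoxymethoxy)-3,9-bis[4-(methoxymethoxy)phenyl]non-4-en-1-yl]-5-methoxy-7-(methoxymethoxy)-4H-chromen-4-one (C1'' epimer mixture) | COc1cc(OCOC)c(C(O)C[C@H](/C=C/C[C@@H](OCOC)CCc2ccc(OCOC)cc2)c2ccc(OCOC)cc2)c2c1C(=O)C=CO2
F7 | step 18 | (2R)-8-[(1S,3R,4E,7S)-1-hydroxy-7-(methoxymethoxy)-3,9-bis[4-(methoxymethoxy)phenyl]non-4-en-1-yl]-5-methoxy-7-(methoxymethoxy)-2-[4-(methoxymethoxy)phenyl]-2,3-dihydro-4H-chromen-4-one | COc1cc(OCOC)c([C@@H](O)C[C@H](/C=C/C[C@@H](OCOC)CCc2ccc(OCOC)cc2)c2ccc(OCOC)cc2)c2c1C(=O)C[C@H](c1ccc(OCOC)cc1)O2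
F8 | step 18 | (E)-1-{2-hydroxy-3-[(1S,3R,4E,7S)-1-hydroxy-7-(methoxymethoxy)-3,9-bis[4-(methoxymethoxy)phenyl]non-4-en-1-yl]-6-methoxy-4-(methoxymethoxy)phenyl}-3-[4-(methoxymethoxy)phenyl]prop-2-en-1-one | COc1cc(OCOC)c([C@@H](O)C[C@H](/C=C/C[C@@H](OCOC)CCc2ccc(OCOC)cc2)c2ccc(OCOC)cc2)c(O)c1C(=O)/C=C/c1ccc(OCOC)cc1
F9 | step 17 | 8-[(1R,3R,4E,7S)-1-hydroxy-7-(methoxymethoxy)-3,9-bis[4-(methoxymethoxy)phenyl]non-4-en-1-yl]-5-methoxy-7-(methoxymethoxy)-4H-chromen-4-one | COc1cc(OCOC)c([C@H](O)C[C@H](/C=C/C[C@@H](OCOC)CCc2ccc(OCOC)cc2)c2ccc(OCOC)cc2)c2c1C(=O)C=CO2
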